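The easy step comes first: the loss of starting material ignores the capture agent, since at 1.25 d the summer run holds 70.4% and the midnight run 70.1%, with 0.050 M against 0.11 M of it.

| flask | starting material | coupling partner | capture agent | temperature | remark | time |
|---|---|---|---|---|---|---|
| summer | 0.050 M | 3 equiv | 0.050 M | 30 °C | run made earlier |  |
| winter | 0.050 M | 3 equiv | 0.070 M | 41 °C | run made earlier |  |
| midnight | 0.050 M | 3 equiv | 0.11 M | 30 °C | run made earlier |  |
| dusk | 0.025 M | 3 equiv | 0.050 M | 41 °C | run made earlier |  |
| Tuesday's | 0.050 M | 3.00 equiv | 0.0500 M | 35 °C | everything together at the start | 4.0 d |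
| Wednesday's | 0.050 M (fed, over 2.5 d) | 3.00 equiv | 0.0500 M | 35 °C | all else is in the flask from the start; the feed brings no volume worth counting | 4.0 d |
| Sunday's | 0.050 M (fed, over 2.5 d) | 3.00 equiv | 0.0500 M |  | the addition at 15 °C, then warmed to 35 °C; the feed brings no volume worth counting | 4.0 d |
| Saturday's | 0.050 M (in portions, 5, over 2.5 d) | 3.00 equiv | 0.0500 M | 35 °C | first portion at the start, last at 2.5 d | 4.0 d |

| run | time / d | target / % | starting material / % |
|---|---|---|---|
| summer | 0.208 | 2.2 | 94.7 |
| summer | 0.333 | 4.8 | 90.5 |
| summer | 0.625 | 7.9 | 82.8 |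
| summer | 1.25 | 13.1 | 70.4 |
| summer | 2.50 | 24.1 | 50.8 |
| winter | 0.417 | 15.5 | 71.0 |
| winter | 1.25 | 34.4 | 38.9 |
| winter | 2.00 | 42.9 | 24.1 |
| winter | 3.00 | 49.5 | 13.9 |
| winter | 5.00 | 56.2 | 3.3 |
| midnight | 0.417 | 3.7 | 89.1 |
| midnight | 1.25 | 10.0 | 70.1 |
| midnight | 2.00 | 14.2 | 57.7 |
| midnight | 3.00 | 19.2 | 44.7 |
| midnight | 5.00 | 25.0 | 28.0 |
| dusk | 0.417 | 9.7 | 84.2 |
| dusk | 1.25 | 23.1 | 61.5 |
| dusk | 2.00 | 32.7 | 46.5 |
| dusk | 3.00 | 41.7 | 33.4 |
| dusk | 5.00 | 50.5 | 17.7 |

(scatter of a reading: 0.5 percentage points)



- the flask with the highest amount of target, in percent of the starting material charged ("all alike" if they lie within 1.5 percentage points) (Tuesday's / Wednesday's / Sunday's / Saturday's / all alike)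
- final target, as a percentage of the starting material charged, in Tuesday's
- final target, as a percentage of the starting material charged, in Wednesday's
- final target, as a percentage of the starting material charged, in Sunday's
- final target, as a percentage of the starting material charged, in Saturday's

So I read the loss as starting material plus coupling partner, allowing for the partner's fall by the formula further down. The summer run at 2.50 d and the winter run at 2.00 d give:

rate constant = 1.99 /M/d at 30 °C, 5.66 /M/d at 41 °C

Interpolating the logarithm by degrees gives 3.20 /M/d at 35 °C, and stretching it gives 0.480 /M/d at 15 °C.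

Rate constant times partner charge (0.150 M) times stay is 1.92 for Tuesday's. I call this product the turnover count: the lifetimes a pseudo-first-order starting material has lived through. Held flat, it leaves 14.7%.

The target's share of what has reacted comes from summer and dusk, both at the flasks' capture charge, though dusk has half the starting material. Their 49.0% and 61.4% interpolate to 54.6%, so Tuesday's would hold 46.6% of target.

The weak link is the flat partner, which loses a third of its charge if all the starting material reacts. With q the equivalents:

left = (q − 1) / (q·exp(count·(q − 1)/q) − 1)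

Tuesday's: left 20.4%, target 43.5%.

A steady feed and equal portions both give a mean stay of 2.75 d.

Wednesday's and Saturday's: count 1.32, left 32.1%, target 37.1%.

Sunday's: count 0.810, left 48.2%, target 28.3%.

The cold stretch of Sunday's adds less than the warm one, so I keep the warm share there.

The forecast names Tuesday's, with 45%, 37.5%, 26% and 37.5% for Tuesday's, Wednesday's, Sunday's and Saturday's, holding “Feeding therefore gains no selectivity and only loses conversion”; it lies above mine for Tuesday's and below mine for Sunday's.

The flasks give 44.2%, 36.7%, 27.2% and 36.2% in that order, with Tuesday's highest.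

    starting material + coupling partner → intermediate A (k = 0.135 /M/h, Ea = 75.0 kJ/mol)
    intermediate A → target (k = 0.728 /h, Ea = 94.0 kJ/mol)
    intermediate A ⇌ intermediate B (K = 16.3, k = 0.00226 /h, Ea = 120 kJ/mol, ΔH = −34.0 kJ/mol)
    capture agent + intermediate A → trapped intermediate (k = 5.85 /M/h, Ea = 61.0 kJ/mol)
    target ⇌ isomer of the product (K = 0.325, k = 0.280 /h, Ea = 105 kJ/mol, ΔH = −40.0 kJ/mol)
    (constants at 35 °C)

In Sunday's, 92.5% of the starting material stood at the end of the feed, and half of the first step's turnover was done by 2.98 d. At the end of Sunday's, intermediate A stood at 0.844%, its half-life towards target being 0.95 h against 1.7 d for starting material, so the starting material is the reading to watch. Tuesday's count of 1.92 ended at 20.1% left. Sunday's neighbour with 12.0 equiv of partner has a count of 3.24, giving 4.72% left and 52.0% target. That neighbour holds 4.83% and 50.4%.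

Readings and results are calculated on assumed constants; the scatter is artificial.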